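Cooling from 25 °C to 0 °C slows the second step, which makes X, by a factor of 5.9, but it slows the third step, which turns Z into D, by more, at 36. So the flask must tell me which of the two counts for more.

- birch: L 0.10 M; Q 0.700 equiv; Z 10 mol%; temperature 25 °C; time 40 min
- maple: L 0.10 M; Q 0.700 equiv; Z 10 mol%; temperature 0 °C; time 40 min

    L + Z → Z + G (k1 = 7.2 L mol⁻¹ s⁻¹, Ea1 = 36.0 kJ mol⁻¹)
    Q + Z + G → Z + X (k2 = 11 L² mol⁻² s⁻¹, Ea2 = 48.0 kJ mol⁻¹)
    Z → D (k3 = 0.0028 s⁻¹, Ea3 = 97.0 kJ mol⁻¹)
    (constants at 25 °C)

- all constants are for 25 °C and move with temperature by the activation energies

- the flask with the highest amount of X, in percent of the L charged ("all alike" if they lie within 1.5 percentage points) (birch / maple / all alike)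
- final X, as a percentage of the L charged, in birch
- final X, as a percentage of the L charged, in maple

I write the balance of Q, which is charged below L and so is the limiting reagent for X: the charge allows 70.0 %. L lasts about 13.9 s in birch, far shorter than the 357 s that Z lives there, and about 52.5 s in maple, far shorter than the 40 min of the run, so in both flasks I take G as all the L not yet turned into X. With k the constant of the second step, w that of the third, q the equivalents of Q and x the part of L made into X:

ln[ q(1 − x) / (q − x) ] = (1 − q) N

N = k [L]start [Z]start (1 − exp(−wt)) / w

x = q(E − 1) / (E − q), with E = exp[(1 − q) N]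

Birch has N = 3.92 and maple has N = 4.09. N counts how many e-fold falls Q would make if G stood at its full charge, over the time Z lives or the clock allows. It gives x = 61.7 % for birch and 62.3 % for maple, a gap of 0.60 percentage points, inside the margin. One number is nearly enough: in birch, G's lag costs about 3.89 % of N, so my figure there sits a little high.

The forecast says all alike, with 61.3 % (59 % to 63.5 %) for birch and 62 % (59.5 % to 64.5 %) for maple: “These effects almost cancel”. My birch figure stands 0.40 points above its figure.

The flasks give 61.2 % in birch and 62.0 % in maple, so all alike, with a gap of 0.80 points. Left ten times as long, birch reads 61.2 % and maple 70.0 %. At that time, N is 3.93 in birch and 20.3 in maple, where x comes to 70.0 %.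

Now take maple with 1.80 equiv of Q. N stays 4.09, and x comes to 98.3 %. That flask gives 98.1 %, with 45 % of its Q left.

(Its constants come from no measurement; no experiment stands behind them.)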